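**Retrosynthetic overview**
- The target is an open-chain 1,3-diketone. It is cut at the C(=O)–CH2 bond beside the 2,4-dihydroxy-5-prenylphenyl ring, with reversed polarity on both sides: an acyl-anion synthon and a phenacyl-cation (enolonium) synthon.
- The acyl anion is the aldehydic C–H of 2,4-dihydroxy-5-prenylbenzaldehyde, activated as an acyl–Rh(III) species by its own 2-OH. The enolonium is the Rh-carbene from the β-keto sulfoxonium ylide of the 4-hydroxy-3-prenylbenzoyl unit.
- The ylide comes from methyl 4-hydroxy-3-prenylbenzoate, made by ortho-C-prenylation of methyl 4-hydroxybenzoate. The aldehyde comes from C5 Friedel–Crafts prenylation of 2,4-dihydroxybenzaldehyde.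
- No ring is formed: both benzene rings are bought, and no protecting groups are used.

Assumption: the target has no stereocentre and no E/Z-defined alkene, so "single enantiomer" means the achiral compound as drawn (diketo form shown; it exists largely as the chelated enol).

**Step 1**
Reactants: 1 methyl 4-hydroxybenzoate
Product: 3 methyl 4-hydroxy-3-(3-methylbut-2-en-1-yl)benzoate, via sodium 4-(methoxycarbonyl)phenolate 2 (not isolated)
Conditions: NaH (1.1 equiv), PhMe, 0 °C → rt, 1 h; then prenyl bromide (1.0 equiv), rt → 50 °C, 16 h; aq. NH4Cl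
Reagents that add atoms: prenyl bromide (1-bromo-3-methylbut-2-ene), CC(C)=CCBr
Why: Ortho-selective C-alkylation of a tight-ion-pair sodium phenolate in a non-polar solvent (phenolate C-allylation, SN2 at the primary allylic bromide followed by rearomatisation), with the para position blocked by the ester and no stereocentre formed.

**Step 2**
Reactants: 3 methyl 4-hydroxy-3-(3-methylbut-2-en-1-yl)benzoate
Product: 4 2-[dimethyl(oxo)-λ6-sulfanylidene]-1-[4-hydroxy-3-(3-methylbut-2-en-1-yl)phenyl]ethan-1-one
Conditions: Me3S(O)I (4 equiv), KOtBu (4 equiv), THF, reflux, 2 h; then 3, reflux, 24 h; aq. NH4Cl to pH 7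
Reagents that add atoms: trimethylsulfoxonium iodide, C[S+](C)(C)=O.[I-]
Why: Acylation of dimethylsulfoxonium methylide (Corey–Chaykovsky reagent) by the methyl ester, followed by deprotonation, gives the stabilised β-keto sulfoxonium ylide; the phenol rides through as its potassium salt (hence excess ylide and reflux) and the prenyl group is inert.

**Step 3**
Reactants: 5 2,4-dihydroxybenzaldehyde
Product: 6 2,4-dihydroxy-5-(3-methylbut-2-en-1-yl)benzaldehyde
Conditions: 2-methylbut-3-en-2-ol (1.2 equiv), BF3·OEt2 (0.3 equiv), 1,4-dioxane, rt, 16 h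
Reagents that add atoms: 2-methylbut-3-en-2-ol, CC(C)(O)C=C
Why: Friedel–Crafts prenylation by the dimethylallyl cation at its primary terminus occurs at C5 (ortho to 4-OH, para to 2-OH, less hindered than C3), with dioxane tempering BF3 so the new o-prenylphenol does not close to a chroman; no stereocentre is formed.

**Step 4**
Reactants: 6 2,4-dihydroxy-5-(3-methylbut-2-en-1-yl)benzaldehyde; 4 2-[dimethyl(oxo)-λ6-sulfanylidene]-1-[4-hydroxy-3-(3-methylbut-2-en-1-yl)phenyl]ethan-1-one
Product: 7 Glycyrdione A, 1-[2,4-dihydroxy-5-(3-methylbut-2-en-1-yl)phenyl]-3-[4-hydroxy-3-(3-methylbut-2-en-1-yl)phenyl]propane-1,3-dione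
Conditions: 6 (1.0 equiv), 4 (1.2 equiv), [Cp*Rh(MeCN)3](SbF6)2 (5 mol %), NaOAc (30 mol %), DCE, 60 °C, N2, 12 h
Reagents that add atoms: none
Why: Proposed new method: the 2-OH of 6 directs acetate-assisted aldehydic C–H rhodation to a five-membered acyl–Rh(III) phenoxide (a catalytic acyl-anion equivalent), ylide 4 binds through carbon and loses DMSO to give an electrophilic α-oxo Rh-carbene (an enolonium equivalent), 1,1-migratory insertion of the acyl group forms the CO–CH2 bond and protonolysis releases the 1,3-diketone; the closest known reaction type is the Cp*Rh(III)-catalysed coupling of salicylaldehydes with sulfoxonium ylides or diazo ketones, which under hot acidic conditions runs on to chromones, and here the acetate buffer, the absence of added acid and 60 °C are chosen to stop at the open diketone and spare the prenyl groups and free phenols; no stereocentre is formed.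

**Compound list**
1 | methyl 4-hydroxybenzoate | COC(=O)c1ccc(O)cc1 | starting material
2 | sodium 4-(methoxycarbonyl)phenolate | COC(=O)c1ccc([O-])cc1.[Na+] | intermediate
3 | methyl 4-hydroxy-3-(3-methylbut-2-en-1-yl)benzoate | COC(=O)c1ccc(O)c(CC=C(C)C)c1 | intermediate
4 | 2-[dimethyl(oxo)-λ6-sulfanylidene]-1-[4-hydroxy-3-(3-methylbut-2-en-1-yl)phenyl]ethan-1-one | CS(C)(=O)=CC(=O)c1ccc(O)c(CC=C(C)C)c1 | intermediate
5 | 2,4-dihydroxybenzaldehyde | O=Cc1ccc(O)cc1O | starting material
6 | 2,4-dihydroxy-5-(3-methylbut-2-en-1-yl)benzaldehyde | O=Cc1cc(CC=C(C)C)c(O)cc1O | intermediate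
7 | Glycyrdione A, 1-[2,4-dihydroxy-5-(3-methylbut-2-en-1-yl)phenyl]-3-[4-hydroxy-3-(3-methylbut-2-en-1-yl)phenyl]propane-1,3-dione | CC(C)=CCc1cc(C(=O)CC(=O)c2cc(CC=C(C)C)c(O)cc2O)ccc1O | target

**Totals**
Total step count: 4. Longest linear sequence: 3 steps (1 → 3 → 4 → 7; steps 1, 2 and 4).

**Three steps most likely to fail**

Step 4 (key coupling). The risks are cyclodehydration of the product to the flavone, binding of the para-phenoxides or the β-diketonate product to rhodium, and carbene O–H insertion into the free phenols. The fallback sets out from 6 and comes back at 7, leaving only the directing 2-OH free during the coupling. Compound 6 is silylated selectively at the non-chelated 4-OH (TIPSCl, imidazole, DMF, 0 °C) to give 2-hydroxy-5-(3-methylbut-2-en-1-yl)-4-[(triisopropylsilyl)oxy]benzaldehyde F4. This is coupled under the same Rh(III) catalysis with the silylated ylide 2-[dimethyl(oxo)-λ6-sulfanylidene]-1-{3-(3-methylbut-2-en-1-yl)-4-[(triisopropylsilyl)oxy]phenyl}ethan-1-one F2 (made from 3 as described in the next fallback). The product is 1-{2-hydroxy-5-(3-methylbut-2-en-1-yl)-4-[(triisopropylsilyl)oxy]phenyl}-3-{3-(3-methylbut-2-en-1-yl)-4-[(triisopropylsilyl)oxy]phenyl}propane-1,3-dione F5. Both silyl ethers are then removed with TBAF/AcOH in THF at 0 °C to give 7.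

Step 2 (ylide formation). The ester of a para-phenoxide is a poor acyl acceptor and may not be acylated even with excess methylide. The fallback sets out from 3 and comes back at 4. The phenol is masked first (TIPSCl, imidazole, DMF, rt) to give methyl 3-(3-methylbut-2-en-1-yl)-4-[(triisopropylsilyl)oxy]benzoate F1. The now normally electrophilic ester is treated with dimethylsulfoxonium methylide (Me3S(O)I, KOtBu, THF, reflux) to give 2-[dimethyl(oxo)-λ6-sulfanylidene]-1-{3-(3-methylbut-2-en-1-yl)-4-[(triisopropylsilyl)oxy]phenyl}ethan-1-one F2. Desilylation with TBAF/AcOH in THF at 0 °C then gives 4.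

Step 3 (C5 prenylation). The risks are modest yield, C3 versus C5 mixtures, bis-prenylation and chroman formation. The fallback sets out from 5 and comes back at 6, replacing the Friedel–Crafts alkylation with halogenation and cross-coupling. Iodination of 5 with ICl in AcOH at rt gives 2,4-dihydroxy-5-iodobenzaldehyde F3, with the regiochemistry fixed at C5. Stille coupling with tributyl(3-methylbut-2-en-1-yl)stannane (Pd(PPh3)4, DMF, 80 °C) then gives the linear prenyl compound 6.

**Further compounds**
F1 | step 2 | methyl 3-(3-methylbut-2-en-1-yl)-4-[(triisopropylsilyl)oxy]benzoate | COC(=O)c1ccc(O[Si](C(C)C)(C(C)C)C(C)C)c(CC=C(C)C)c1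
F2 | step 2 | 2-[dimethyl(oxo)-λ6-sulfanylidene]-1-{3-(3-methylbut-2-en-1-yl)-4-[(triisopropylsilyl)oxy]phenyl}ethan-1-one | CS(C)(=O)=CC(=O)c1ccc(O[Si](C(C)C)(C(C)C)C(C)C)c(CC=C(C)C)c1
F3 | step 3 | 2,4-dihydroxy-5-iodobenzaldehyde | O=Cc1cc(I)c(O)cc1O
F4 | step 4 | 2-hydroxy-5-(3-methylbut-2-en-1-yl)-4-[(triisopropylsilyl)oxy]benzaldehyde | O=Cc1cc(CC=C(C)C)c(O[Si](C(C)C)(C(C)C)C(C)C)cc1O
F5 | step 4 | 1-{2-hydroxy-5-(3-methylbut-2-en-1-yl)-4-[(triisopropylsilyl)oxy]phenyl}-3-{3-(3-methylbut-2-en-1-yl)-4-[(triisopropylsilyl)oxy]phenyl}propane-1,3-dione | CC(C)=CCc1cc(C(=O)CC(=O)c2cc(CC=C(C)C)c(O[Si](C(C)C)(C(C)C)C(C)C)cc2O)ccc1O[Si](C(C)C)(C(C)C)C(C)C
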